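Remarks on the chemistry: labdane numbering is used for the target and for the bicyclic compounds 11, 12, 14 and 15. Compounds 1–10 keep abietane numbering, in which abietane C14 is the carbon that becomes labdane C17. Commercial abietic acid (1) is assumed to be purified before use, and half ester 13 is taken as the commercial (R)-enantiomer.

## Structural features

The target is a labdane: a trans-decalin (ring A = C1–C5 and C10, ring B = C5–C10) with an exocyclic methylene C8=C17 and a branch on C9, C11–C12–C13(C16)–C14–C15O2H. Four contiguous stereocentres lie along C4–C5–C10–C9: quaternary C4 (axial 4β-CH3, equatorial 4α-CO2Me, so C18 is the ester), C5 (α-H), quaternary C10 (β-CH3) and C9 (equatorial β chain, α-H). The fifth stereocentre, C13 (R), stands alone in the chain, next to the C14 methylene of the free C15 acid and separated from C9 by the methylenes C11 and C12, so nothing in the ring block can direct it. The fragile group is the 1,1-disubstituted C8=C17 alkene: acid moves it into ring B and lets a C12 or C15 carboxyl lactonise onto C8, and ozone, peracids and hydrogenation attack it. The two carboxyl groups differ only in hindrance (tertiary neopentyl-type C18 ester against the primary-chain C15 acid). The real difficulty is twofold: C4 with its equatorial ester inside the C4/C5/C10/C9 array, which is the epimer that radical cyclisation of ester-bearing polyenes or enolate methylation is not expected to give, and the remote C13. The key step exploits the C11–C12 bond: both carbons are plain methylenes, and C12–C13(C16)–C14–C15 is exactly a 3-methylglutaric half ester less CO2, so an anodic decarboxylative radical coupling can join two acids there without touching either stereochemical domain. The ring block, with C4, C5, C9, C10 and the C18 carboxyl, is identical with rings A and B of abietic acid, whose ring C carbon C14 is the future C17.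

## Logic of the disconnections

15 ⇒ 14. No skeletal bond is cut; only the C15–O bond of a methyl ester is restored. The radical partner of the key step must carry its second carboxyl blocked, and the two esters of 14 differ enough in hindrance to be told apart at the end. The gain is a C15 acid that stays silent during the electrolysis. The forward step must stop at C15 and must be worked up without acid strong enough to move C8=C17.

14 ⇒ 12 + 13. The C11–C12 bond is cut. In one sentence the whole route is a mixed Kolbe electrolysis of 12 with 13. This is the only bond between the ring stereocentres and C13, and both of its carbons are unfunctionalised methylenes that can each be a primary radical born from a carboxylate. A C22 diester with five stereocentres becomes a C17 acid holding the four ring centres and a C7 half ester holding C13, and the two domains no longer have to be related by any reaction. The forward step demands cross- over homo-coupling, combination of the C11 radical faster than its cyclisation onto C8 or its oxidation, survival of C8=C17 at the anode, and no ester migration in 13.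

12 ⇒ 11 ⇒ 10 ⇒ 8. The C12 carboxyl is traced back through the aldehyde and an α-ketol to a ketone, so the C12–C13 bond is restored retrosynthetically. The chain C11–C12–C13(=O)–CH(CH3)2 is what ring C of the pool material leaves on C9, so the acid needs trimming only and no carbon–carbon bond formation. The forward steps demand enolisation at the C12 methylene and not at the isopropyl methine, and oxidants that spare C8=C17.

8 ⇒ 5 ⇒ 4. No carbon–carbon bond is cut; the exocyclic double bond is moved to C7=C8 and C14 is raised to the aldehyde. An allylic diazene derived from the enal loses N2 with hydrogen delivery to C7, which places the alkene exocyclic by mechanism and not by thermodynamics. The gain is that the fragile alkene is born under neutral conditions from a robust enal. The demand is chemoselectivity for the aldehyde over the C13 ketone.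

4 ⇒ 2 ⇒ 1. C13 and C14 are reconnected as a double bond, which closes ring C; then the ester goes back to the acid. This turns the seco compound into a resin acid that already holds C4, C5, C9 and C10 in the right configurations, including the equatorial-ester quaternary C4. All ring stereochemistry is therefore bought and not made. The forward cleavage must select C13=C14 in the presence of C7=C8 and must not epimerise C9.

## Other disconnections considered

Alternative 1: the first to come to mind. Cut C4–C5 and C9–C10 in a biomimetic bicyclisation. The forward key step would be an oxidative radical cyclisation (Mn(OAc)3, Cu(OAc)2) of the acyclic β-keto diester A1, which already carries C13, to the bicyclic keto diester A2, with C8=C17 formed by β-hydride loss from the organocopper intermediate.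
- Structure: in the chair transition state the ester on the radical carbon is expected to sit axial, anti to the ring ketone, so A2 would carry the ester cis to the C10 methyl, the C4 epimer of the target.
- Mechanism: C13 of A1 is too far from the forming centres to bias the ring enantiofaces, so two diastereomers in about equal amounts are expected unless an auxiliary is added.
- Step economy: the C3 ketone must be removed afterwards, and A1 is itself a multistep assembly.

The chosen plan buys the correct C4 instead.

Alternative 2: cut at C13 and create this centre last under catalyst control. The forward key step would be a Horner–Wadsworth–Emmons olefination of methyl ketone A3 to enoate A4, then an enantioselective copper hydride 1,4-reduction (Cu(OAc)2, chiral bisphosphine, silane) to 14.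
- Structure: olefination of a ketone flanked by CH2 and CH3 is expected to give E/Z mixtures, and the two isomers lead to opposite configurations at C13.
- Mechanism: the catalyst would have to act with no help from the substrate.
- Step economy: A3 needs several carbon-adjusting steps from the seco series, whereas the Kolbe coupling brings C13 in preformed in one operation.

Alternative 3: cut C9–C11 while creating C8=C17. The forward key step would be a Johnson–Claisen rearrangement of the bicyclic allylic alcohol A5 (C8=C9 alkene, C17 hydroxymethyl) with triethyl orthoacetate, giving ester A6 with the acetate arm on C9 and the exocyclic methylene in one step.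
- Structure and mechanism: the new C9–C11 bond is expected to form on the α face, anti to the axial C10 methyl next to C9. That gives the axial 9α chain, the C9 epimer of what is needed (A6 is drawn as that epimer), and C9 cannot be corrected by epimerisation.
- Step economy: A5 would itself take several steps.

The chosen plan never forms a bond at C9.

Key step: step 8

## Route

Step 1
Reactants: 1 abietic acid
Product: 2 methyl abietate
Conditions: MeI, K2CO3, DMF, rt
Reagents that add atoms: iodomethane, CI
Why: SN2 O-alkylation of the carboxylate, which works on the hindered C4 acid where acid-catalysed esterification is slow and would isomerise the diene; no stereocentre is touched.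

Step 2
Reactants: 2 methyl abietate
Product: 4 methyl 13,14-dioxo-13,14-secoabiet-7-en-18-oate (C8 enal, C9 chain CH2CH2C(=O)CH(CH3)2), via abietene diol 3 (not isolated)
Conditions: OsO4 (2 mol%), NMO (1.1 equiv), acetone/H2O, 0 °C to rt; then NaIO4 (1.5 equiv), rt
Reagents that add atoms: OsO4 (oxygen carrier, regenerated by NMO), O=[Os](=O)(=O)=O; N-methylmorpholine N-oxide, C[N+]1([O-])CCOCC1; water, O
Why: Two-stage Lemieux–Johnson sequence: syn dihydroxylation is expected at the distal, more accessible C13=C14 bond (C7=C8 is flanked by the ring fusion and C9) to give cis-diol 3, whose facial sense is immaterial, and periodate glycol cleavage then opens ring C to the C13 ketone and C14 aldehyde. The remaining C7=C8 bond becomes conjugated with the aldehyde and is deactivated towards further osmylation; the near-neutral medium leaves C9 untouched.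

Step 3
Reactants: 4 methyl 13,14-dioxo-13,14-secoabiet-7-en-18-oate
Product: 5 14-(E)-tosylhydrazone of 4
Conditions: TsNHNH2 (1.05 equiv), EtOH, rt
Reagents that add atoms: 4-methylbenzenesulfonohydrazide, Cc1ccc(cc1)S(=O)(=O)NN
Why: Hydrazone condensation; with one equivalent the aldehyde should react far faster than the hindered isopropyl ketone.

Step 4
Reactants: 5 14-(E)-tosylhydrazone of 4
Product: 8 methyl 13-oxo-13,14-secoabiet-8(14)-en-18-oate (exocyclic methylene, isopropyl ketone), via borylated allyl hydrazide 6 (not isolated), via allylic diazene 7 (not isolated)
Conditions: catecholborane (1.1 equiv), CHCl3, 0 °C; then NaOAc·3H2O, 60 °C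
Reagents that add atoms: none
Why: Alkene-transposing reduction of an α,β-unsaturated tosylhydrazone: 1,2-hydride addition to C=N gives 6, acetate releases sulfinate to give diazene 7, and 7 loses N2 through a six-membered retro-ene transition state that delivers hydrogen to C7 and leaves the double bond exocyclic at C8=C14. The position of the alkene is fixed by the mechanism under non-acidic conditions, and the hindered ketone is expected to be reduced much more slowly than the sulfonylhydrazone.

Step 5
Reactants: 8 methyl 13-oxo-13,14-secoabiet-8(14)-en-18-oate
Product: 10 methyl 12-hydroxy-13-oxo-13,14-secoabiet-8(14)-en-18-oate (both C12 epimers), via potassium enolate 9 (not isolated)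
Conditions: KN(SiMe3)2 (1.1 equiv), THF, −78 °C; then 2-(phenylsulfonyl)-3-phenyloxaziridine, −78 °C; aq. NH4Cl
Reagents that add atoms: 2-(phenylsulfonyl)-3-phenyloxaziridine, O=S(=O)(c1ccccc1)N1OC1c1ccccc1
Why: Kinetic enolisation by the bulky amide at the C12 methylene and not at the isopropyl methine, followed by electrophilic oxygen transfer from the N-sulfonyloxaziridine to the enolate. The new C12 carbinol centre is formed unselectively and is destroyed in step 6; the C18 ester has no α-hydrogen and the alkene is inert.

Step 6
Reactants: 10 methyl 12-hydroxy-13-oxo-13,14-secoabiet-8(14)-en-18-oate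
Product: 11 methyl 12-oxo-13,14,15,16-tetranorlabd-8(17)-en-18-oate (aldehyde)
Conditions: Pb(OAc)4 (1.2 equiv), MeOH/CH2Cl2, 0 °C
Reagents that add atoms: none
Why: Glycol-type cleavage of the α-ketol through its methyl hemiketal breaks C12–C13, leaving C12 as the aldehyde and expelling the isobutyryl group as its methyl ester; the isolated alkene should not react with Pb(OAc)4 at 0 °C in the short reaction time.

Step 7
Reactants: 11 methyl 12-oxo-13,14,15,16-tetranorlabd-8(17)-en-18-oate
Product: 12 13,14,15,16-tetranorlabd-8(17)-ene-12,18-dioic acid 18-methyl ester (bicyclic acetic acid)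
Conditions: NaClO2, NaH2PO4, 2-methyl-2-butene, t-BuOH/H2O, 0 °C to rt
Reagents that add atoms: sodium chlorite, [Na+].[O-]Cl=O
Why: Pinnick oxidation; 2-methyl-2-butene scavenges HOCl so that C8=C17 is not chlorinated, and the phosphate buffer is too weakly acidic to lactonise the acid onto C8.

Step 8
Reactants: 12 13,14,15,16-tetranorlabd-8(17)-ene-12,18-dioic acid 18-methyl ester; 13 (R)-5-methoxy-3-methyl-5-oxopentanoic acid (methyl hydrogen (R)-3-methylglutarate)
Product: 14 dimethyl (13R)-labd-8(17)-ene-15,18-dioate
Conditions: 12 (1 equiv), 13 (8 equiv), NaOMe (5 mol% of total acid), MeOH; undivided cell, Pt anode, Pt cathode, constant current ca. 0.25 A cm−2, 10–15 °C, until slightly basic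
Reagents that add atoms: none
Why: Mixed Kolbe electrolysis (anodic decarboxylative radical–radical cross-coupling): the carboxylates of 12 and 13 adsorbed on the Pt anode are each oxidised by one electron, the acyloxy radicals lose CO2 at once, and the primary radicals at C11 (from 12) and C12 (from 13) combine in the dense radical layer at the electrode to form the C11–C12 bond, while protons are reduced to H2 at the cathode. The closest known reaction type is the classical co-electrolysis of an alkanoic acid with a dicarboxylic acid half ester, β-methyl-branched half esters included. No ring is closed and no stereocentre is created: C4, C5, C9 and C10 arrive fixed in 12 and C13 arrives fixed in 13, where it is the neighbour of the radical carbon and never a radical itself; C9, although next to the C11 radical, keeps its hydrogen. Cross- over homo-coupling of the valuable partner is secured statistically by the eightfold excess of the cheap 13, whose symmetrical dimer diester is removed by distillation or chromatography. Radical combination over two-electron oxidation to a cation is secured by the non-stabilised primary nature of both radicals, smooth Pt, high current density and the weakly acidic methanolic medium. The homoallylic C11 radical could in principle close onto C8 (3-exo) and reopen with ring expansion, but such rearrangements are expected to be orders of magnitude slower than radical–radical combination at Kolbe radical densities, and the carboxylate layer on the anode shields the isolated C8=C17 alkene from direct oxidation. Both methyl esters are inert, and low temperature and short electrolysis time limit ester migration in 13 through its cyclic anhydride.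

Step 9
Reactants: 14 dimethyl (13R)-labd-8(17)-ene-15,18-dioate
Product: 15 (13R)-labd-8(17)-ene-15,18-dioic acid 18-methyl ester (target, 4R,5R,9S,10R,13R)
Conditions: LiOH·H2O (3 equiv), THF/MeOH/H2O, rt; then cold 0.5 M HCl to pH 4
Reagents that add atoms: lithium hydroxide, [Li+].[OH-]
Why: Saponification by acyl–oxygen cleavage at the unhindered C15 ester; the C18 ester on quaternary C4, shielded by the axial C19 methyl, should be inert at rt. C13 is not α to the carboxylate and cannot epimerise, and the brief cold acidification is too mild to move C8=C17.

## Compound list

1 | abietic acid (abieta-7,13-dien-18-oic acid) | CC(C)C3=CC1=CC[C@@H]2[C@](C)(CCC[C@@]2(C)C(=O)O)[C@H]1CC3 | starting material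
2 | methyl abietate | CC(C)C3=CC1=CC[C@@H]2[C@](C)(CCC[C@@]2(C)C(=O)OC)[C@H]1CC3 | intermediate
3 | methyl 13β,14β-dihydroxyabiet-7-en-18-oate (cis-diol, drawn as the β,β isomer) | CC(C)[C@]3(O)[C@@H](O)C1=CC[C@@H]2[C@](C)(CCC[C@@]2(C)C(=O)OC)[C@H]1CC3 | intermediate (not isolated)
4 | methyl 13,14-dioxo-13,14-secoabiet-7-en-18-oate | O=CC1=CC[C@@H]2[C@](C)(CCC[C@@]2(C)C(=O)OC)[C@H]1CCC(=O)C(C)C | intermediate
5 | 14-(E)-tosylhydrazone of 4 | Cc1ccc(cc1)S(=O)(=O)N/N=C/C1=CC[C@@H]2[C@](C)(CCC[C@@]2(C)C(=O)OC)[C@H]1CCC(=O)C(C)C | intermediate
6 | N-(1,3,2-benzodioxaborol-2-yl) allylic tosylhydrazide from 5 | Cc1ccc(cc1)S(=O)(=O)NN(CC1=CC[C@@H]2[C@](C)(CCC[C@@]2(C)C(=O)OC)[C@H]1CCC(=O)C(C)C)B1Oc2ccccc2O1 | intermediate (not isolated)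
7 | allylic diazene (C14–N=NH) | N=NCC1=CC[C@@H]2[C@](C)(CCC[C@@]2(C)C(=O)OC)[C@H]1CCC(=O)C(C)C | intermediate (not isolated)
8 | methyl 13-oxo-13,14-secoabiet-8(14)-en-18-oate | C=C1CC[C@@H]2[C@](C)(CCC[C@@]2(C)C(=O)OC)[C@H]1CCC(=O)C(C)C | intermediate
9 | potassium (Z)-enolate of 8 (C12=C13) | C=C1CC[C@@H]2[C@](C)(CCC[C@@]2(C)C(=O)OC)[C@H]1C/C=C(\[O-])C(C)C.[K+] | intermediate (not isolated)
10 | methyl 12-hydroxy-13-oxo-13,14-secoabiet-8(14)-en-18-oate (C12 epimers) | C=C1CC[C@@H]2[C@](C)(CCC[C@@]2(C)C(=O)OC)[C@H]1CC(O)C(=O)C(C)C | intermediate
11 | methyl 12-oxo-13,14,15,16-tetranorlabd-8(17)-en-18-oate | C=C1CC[C@@H]2[C@](C)(CCC[C@@]2(C)C(=O)OC)[C@H]1CC=O | intermediate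
12 | 13,14,15,16-tetranorlabd-8(17)-ene-12,18-dioic acid 18-methyl ester | C=C1CC[C@@H]2[C@](C)(CCC[C@@]2(C)C(=O)OC)[C@H]1CC(=O)O | intermediate
13 | (R)-5-methoxy-3-methyl-5-oxopentanoic acid | COC(=O)C[C@H](C)CC(=O)O | starting material
14 | dimethyl (13R)-labd-8(17)-ene-15,18-dioate | C=C1CC[C@@H]2[C@](C)(CCC[C@@]2(C)C(=O)OC)[C@H]1CC[C@@H](C)CC(=O)OC | intermediate
15 | (13R)-labd-8(17)-ene-15,18-dioic acid 18-methyl ester | C=C1CC[C@@H]2[C@](C)(CCC[C@@]2(C)C(=O)OC)[C@H]1CC[C@@H](C)CC(=O)O | target

## Step count and least certain steps

Total step count: 9. Longest linear sequence: 9 steps (1 to 15); 13 enters at step 8.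

Step 8 (key step). What may go wrong:
- statistical homo-coupling that consumes 12;
- anodic or radical attack on the C8=C17 alkene;
- over-oxidation of the C11 radical to the cation (Hofer–Moest pathway) with lactonisation or methyl ether formation;
- ester migration in 13 through the cyclic anhydride, which would erode the configuration at C13.

Fallback, setting out from 12 and 13 and returning at 14: 12 is converted into its N-hydroxyphthalimide ester F1 (N-hydroxyphthalimide, N,N′-diisopropylcarbodiimide). 13 is converted by iododecarboxylation (PhI(OAc)2, I2, hν) into methyl (S)-4-iodo-3-methylbutanoate F2 and then, with Zn and LiCl in THF, into (S)-(4-methoxy-2-methyl-4-oxobutyl)zinc iodide F3. A decarboxylative alkyl–alkyl Negishi-type coupling of F1 with F3 under NiCl2·glyme and 4,4′-di-tert-butyl-2,2′-bipyridine should then give 14 without an electrode and without excess radical partner.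

Step 2. What may go wrong: poor site selectivity of the osmylation between C13=C14 and C7=C8, or a second osmylation at the diol stage before cleavage. Fallback, from 2 back to 4: electrophilic epoxidation (mCPBA, NaHCO3, CH2Cl2, 0 °C), whose site selectivity follows alkene nucleophilicity and access, to methyl 13β,14β-epoxyabiet-7-en-18-oate F4, then opening and cleavage of the epoxide with H5IO6 in aqueous THF to give 4.

Step 4. What may go wrong: competing reduction of the C13 ketone by catecholborane, hydrazone formation at the ketone in step 3, or loss of sulfinate before reduction with isomerisation of the diene. Fallback, from 4 back to 8: NaBH4 reduces both carbonyl groups of 4 to methyl 13,14-dihydroxy-13,14-secoabiet-7-en-18-oate F5. Mitsunobu displacement of its primary allylic hydroxyl with 2-nitrobenzenesulfonylhydrazide (PPh3, diethyl azodicarboxylate, −30 °C to rt) gives, through the same kind of allylic diazene, methyl 13-hydroxy-13,14-secoabiet-8(14)-en-18-oate F6. Swern oxidation returns 8.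

Step 5. What may go wrong: incomplete regiocontrol of the enolisation, addition of the enolate to the sulfonimine by-product, or over-oxidation to the 1,2-diketone. Fallback, from 8 back to 10: the kinetic enolate is trapped (LiN(iPr)2, Me3SiCl, THF, −78 °C) as the trimethylsilyl enol ether F7, which is purified and submitted to a Rubottom oxidation (mCPBA, NaHCO3, CH2Cl2, −20 °C, then mild desilylation). This relies on the much higher nucleophilicity of the silyl enol ether compared with the 1,1-disubstituted alkene.

## Further compounds

F1 | step 8 | 1,3-dioxoisoindolin-2-yl ester of 12 | C=C1CC[C@@H]2[C@](C)(CCC[C@@]2(C)C(=O)OC)[C@H]1CC(=O)ON1C(=O)c2ccccc2C1=O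
F2 | step 8 | methyl (S)-4-iodo-3-methylbutanoate | COC(=O)C[C@H](C)CI
F3 | step 8 | (S)-(4-methoxy-2-methyl-4-oxobutyl)zinc iodide | COC(=O)C[C@H](C)C[Zn]I
F4 | step 2 | methyl 13β,14β-epoxyabiet-7-en-18-oate | CC(C)[C@@]34O[C@H]4C1=CC[C@@H]2[C@](C)(CCC[C@@]2(C)C(=O)OC)[C@H]1CC3
F5 | step 4 | methyl 13,14-dihydroxy-13,14-secoabiet-7-en-18-oate (C13 epimers) | OCC1=CC[C@@H]2[C@](C)(CCC[C@@]2(C)C(=O)OC)[C@H]1CCC(O)C(C)C
F6 | step 4 | methyl 13-hydroxy-13,14-secoabiet-8(14)-en-18-oate (C13 epimers) | C=C1CC[C@@H]2[C@](C)(CCC[C@@]2(C)C(=O)OC)[C@H]1CCC(O)C(C)C
F7 | step 5 | (Z)-trimethylsilyl enol ether of 8 (C12=C13) | C=C1CC[C@@H]2[C@](C)(CCC[C@@]2(C)C(=O)OC)[C@H]1C/C=C(\O[Si](C)(C)C)C(C)C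
A1 | alternative 1 | dimethyl (6E,10E,14R)-2,6,10,14-tetramethyl-3-oxohexadeca-6,10-dienedioate | COC(=O)C(C)C(=O)CC/C(C)=C/CC/C(C)=C/CC[C@@H](C)CC(=O)OC
A2 | alternative 1 | dimethyl (13R)-3-oxolabd-8(17)-ene-15,19-dioate (axial C4 ester, one ring enantiomer drawn) | C=C1CC[C@@H]2[C@](C)(CCC(=O)[C@]2(C)C(=O)OC)[C@H]1CC[C@@H](C)CC(=O)OC
A3 | alternative 2 | methyl 13-oxo-14,15-dinorlabd-8(17)-en-18-oate | C=C1CC[C@@H]2[C@](C)(CCC[C@@]2(C)C(=O)OC)[C@H]1CCC(C)=O
A4 | alternative 2 | dimethyl (13E)-labda-8(17),13-diene-15,18-dioate | C=C1CC[C@@H]2[C@](C)(CCC[C@@]2(C)C(=O)OC)[C@H]1CC/C(C)=C/C(=O)OC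
A5 | alternative 3 | methyl 17-hydroxy-11,12,13,14,15,16-hexanorlabd-8-en-18-oate | OCC1=C[C@@]2(C)CCC[C@@](C)(C(=O)OC)[C@@H]2CC1
A6 | alternative 3 | 12-ethyl 18-methyl 9-epi-13,14,15,16-tetranorlabd-8(17)-ene-12,18-dioate | C=C1CC[C@@H]2[C@](C)(CCC[C@@]2(C)C(=O)OC)[C@@H]1CC(=O)OCC
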